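**Plan**

- Retrosynthesis: the ester C15–O bond is cut first (back to (S)-solketal), then the C3–C4 bond of ring A, then the C9–C11 bond together with a 1,3-carbonyl transposition, and last the two alkyl bonds at C10 (C10–C1 and C10–CH3). This leads back to (S)-carvone.
- Enabling feature: ring B (C5–C10), with the C7 ketone, the C8 methyl, C6H2 and a three-carbon unit on C5, is carvone. The gem-dimethyl carbon C4 is the inner carbon of an isopropenyl group plus one hydrogen atom, so Markovnikov hydrogen-atom transfer to the C5 isopropenyl group gives the tertiary C4 radical. This radical closes ring A onto C3, the C=N carbon at the end of the three-carbon arm on C10.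
- Forward: ring B is bought; C10 is made quaternary by methylation and then allylation; the C11–C15 chain adds to the ketone as an alkyllithium and an oxidative transposition gives the C7 enone; the allyl terminus becomes the C3 aldehyde and its tosylhydrazone; an iron hydride radical cyclization closes ring A with traceless loss of the nitrogen acceptor; oxidation at C15, esterification and acetonide removal finish the route.
- Stereochemistry: C5 comes from (S)-carvone; C10 is set by allylation anti to the isopropenyl group, which fixes the trans ring fusion before ring A exists; C13 comes from methyl (R)-3-methylglutarate; the glycerol centre comes from (S)-solketal.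

Key step: step 11

Remark: labdane numbering is used for positions (ring A = C1–C5 and C10, ring B = C5–C10, chain C11–C15). The three chiral building blocks are taken to be commercial in the stated configuration. The methylated carvone is carried forward as its epimer mixture; the list shows the major trans isomer.

**Route**

Step 1
Reactants: 1 (S)-carvone
Product: 2 6-methylcarvone
Conditions: LDA (LiN(i-Pr)2), THF, −78 °C; MeI, −78 to 0 °C
Reagents that add atoms: iodomethane, CI
Why: Kinetic deprotonation at the only sp3 carbon alpha to the ketone gives the cross-conjugated lithium enolate, which is methylated (enolate alkylation) mainly anti to the isopropenyl group; this centre need not be controlled because step 2 enolizes it again.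

Step 2
Reactants: 2 6-methylcarvone
Product: 3 6-allyl-6-methylcarvone
Conditions: LDA (LiN(i-Pr)2), THF, −78 °C; allyl bromide, DMPU, −78 to 0 °C
Reagents that add atoms: allyl bromide, C=CCBr
Why: Enolate alkylation of the now trisubstituted alpha carbon, in which the allylic bromide should attack the face opposite the adjacent isopropenyl group, so the allyl group ends trans and the methyl group cis to it, the C10 configuration of the target relative to C5 (substrate control).

Step 3
Reactants: 4 methyl hydrogen (R)-3-methylglutarate
Product: 5 methyl (R)-5-hydroxy-3-methylpentanoate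
Conditions: BH3·SMe2, THF, 0 °C to rt; MeOH then water; used crude
Reagents that add atoms: none
Why: Chemoselective borane reduction, in which the carboxylic acid is reduced much faster than the methyl ester, so the two arms of the glutarate are told apart and the stereocenter is untouched.

Step 4
Reactants: 5 methyl (R)-5-hydroxy-3-methylpentanoate
Product: 6 methyl (S)-5-iodo-3-methylpentanoate
Conditions: I2, PPh3, imidazole, CH2Cl2, 0 °C to rt
Reagents that add atoms: iodine, II
Why: Appel-type iodination of the primary alcohol by SN2 displacement at CH2; the remote stereocenter is not involved (the descriptor changes only through the priority rules).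

Step 5
Reactants: 6 methyl (S)-5-iodo-3-methylpentanoate
Product: 7 (S)-5-iodo-3-methylpentan-1-ol
Conditions: i-Bu2AlH (2.2 equiv), CH2Cl2, −78 to 0 °C; aqueous work-up
Reagents that add atoms: none
Why: Ester reduction with i-Bu2AlH at low temperature gives the primary alcohol and should leave the primary iodide intact.

Step 6
Reactants: 7 (S)-5-iodo-3-methylpentan-1-ol
Product: 8 silyl ether iodide
Conditions: TBSCl, imidazole, CH2Cl2, 0 °C
Reagents that add atoms: tert-butyldimethylsilyl chloride, CC(C)(C)[Si](C)(C)Cl
Why: Standard silylation of a primary alcohol; the silyl ether masks C15 through the organolithium, chromium, palladium and radical steps.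

Step 7
Reactants: 8 silyl ether iodide; 3 6-allyl-6-methylcarvone
Product: 10 tertiary allylic alcohol, via alkyllithium 9 (not isolated)
Conditions: 8 (1.3 equiv), t-BuLi (2.6 equiv), Et2O/pentane, −78 °C; then 3, −78 to −20 °C; then H2O
Reagents that add atoms: none
Why: Iodine–lithium exchange gives the primary alkyllithium, which should add 1,2 to the enone carbonyl (the quaternary neighbour has no alpha hydrogen); the configuration of the new carbinol carbon is of no consequence because step 8 makes it sp2.

Step 8
Reactants: 10 tertiary allylic alcohol
Product: 11 allyl enone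
Conditions: pyridinium chlorochromate [C5H5NH][CrO3Cl] (3 equiv), 4 Å molecular sieves, CH2Cl2, rt
Reagents that add atoms: pyridinium chlorochromate, [O-][Cr](=O)(=O)Cl.c1cc[nH+]cc1
Why: Babler–Dauben oxidative transposition, in which the tertiary allylic chromate ester undergoes a [3,3] shift to the less hindered secondary allylic chromate that is oxidized to the C7 ketone with a tetrasubstituted C8=C9 bond; isolated alkenes and the silyl ether are inert.

Step 9
Reactants: 11 allyl enone
Product: 12 aldehyde
Conditions: PdCl2(PhCN)2 (10 mol %), CuCl2·2H2O (10 mol %), AgNO2 (5 mol %), O2 (1 atm), t-BuOH/MeNO2 15:1, rt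
Reagents that add atoms: dioxygen, O=O
Why: Nitrite-co-catalysed aldehyde-selective (anti-Markovnikov) Wacker oxidation of the monosubstituted alkene; the 1,1-disubstituted isopropenyl group and the tetrasubstituted enone should not react, and the quaternary carbon next to the allyl CH2 further disfavours attack at the internal carbon.

Step 10
Reactants: 12 aldehyde
Product: 13 tosylhydrazone
Conditions: TsNHNH2 (1.05 equiv), MeOH, rt
Reagents that add atoms: p-toluenesulfonyl hydrazide, NNS(=O)(=O)c1ccc(C)cc1
Why: Condensation of the aldehyde with the sulfonyl hydrazide at room temperature; the hindered, conjugated C7 ketone should not compete.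

Step 11
Reactants: 13 tosylhydrazone
Product: 16 bicyclic silyl ether, via sulfonylhydrazide 14 (not isolated), via alkyl diazene 15 (not isolated)
Conditions: Fe(acac)3 (30 mol %), PhSiH3 (2.5 equiv), EtOH/THF, 60 °C; then NaOAc, 70 °C
Reagents that add atoms: none
Why: Fe(acac)3 and PhSiH3 in EtOH form an iron hydride that transfers a hydrogen atom to the CH2 terminus of the isopropenyl group (Markovnikov), so the tertiary radical arises at C4, which already carries both methyl groups; this nucleophilic radical adds to the electrophilic hydrazone carbon C3, the nitrogen radical is reduced and protonated to hydrazide 14, and base-induced loss of p-toluenesulfinate gives diazene 15, which loses N2 and leaves C3 as CH2. The closest known reaction types are the iron hydride (Mukaiyama-type hydrogen-atom-transfer) reductive coupling of unactivated 1,1-disubstituted alkenes with aldehyde sulfonylhydrazones and the hydrogen-atom-transfer cyclization of alkene-tethered hydrazones. Ring A closes in the 6-exo-trig mode through a chair-like transition state. No new stereocenter remains: C4 bears two methyl groups, the C3 centre of 14 disappears with N2, and the trans ring fusion follows from the trans relation of the C10 arm and the C5 isopropenyl group set in steps 1 and 2. The step needs hydrogen-atom transfer to the isopropenyl group only, which the substrate secures because the other alkene is a tetrasubstituted, electron-poor enone that accepts a hydrogen atom far more slowly. It also needs ring closure to outrun reduction of the tertiary radical, which the three-atom tether and the polarity-matched C=N acceptor should favour.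

Step 12
Reactants: 16 bicyclic silyl ether
Product: 17 carboxylic acid
Conditions: CrO3, H2SO4, H2O, acetone, 0 °C to rt
Reagents that add atoms: water, O
Why: Jones oxidation under acidic conditions should cleave the primary silyl ether and oxidize the freed alcohol through the aldehyde hydrate to the acid in one flask; the tetrasubstituted enone is stable to CrO3.

Step 13
Reactants: 17 carboxylic acid; 18 (S)-solketal
Product: 19 acetonide ester
Conditions: N,N′-diisopropylcarbodiimide, DMAP (cat.), CH2Cl2, 0 °C to rt
Reagents that add atoms: none
Why: Steglich esterification of the acid with the primary alcohol of the acetonide; no stereocenter is touched.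

Step 14
Reactants: 19 acetonide ester
Product: 20 CNP0316600.2
Conditions: AcOH/H2O 4:1, 40 °C
Reagents that add atoms: none
Why: Mild acid hydrolysis of the isopropylidene acetal; at this acidity and temperature acyl migration in the 1-monoacylglycerol, which would erode the glycerol stereocenter, should be slow.

**Compound list**

1 | (S)-(+)-carvone, (5S)-2-methyl-5-(prop-1-en-2-yl)cyclohex-2-en-1-one | O=C1C(C)=CC[C@H](C(C)=C)C1 | starting material
2 | 6-methylcarvone, (5S)-2,6-dimethyl-5-(prop-1-en-2-yl)cyclohex-2-en-1-one, epimers at C6, major trans (5S,6R) isomer drawn | O=C1C(C)=CC[C@H](C(C)=C)[C@H]1C | intermediate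
3 | 6-allyl-6-methylcarvone, (5R,6R)-2,6-dimethyl-6-(prop-2-en-1-yl)-5-(prop-1-en-2-yl)cyclohex-2-en-1-one, allyl trans and methyl cis to the isopropenyl group | O=C1C(C)=CC[C@H](C(C)=C)[C@@]1(C)CC=C | intermediate
4 | methyl hydrogen (R)-3-methylglutarate, (3R)-5-methoxy-3-methyl-5-oxopentanoic acid | OC(=O)C[C@@H](C)CC(=O)OC | starting material
5 | methyl (3R)-5-hydroxy-3-methylpentanoate | OCC[C@@H](C)CC(=O)OC | intermediate
6 | methyl (3S)-5-iodo-3-methylpentanoate | ICC[C@@H](C)CC(=O)OC | intermediate
7 | (3S)-5-iodo-3-methylpentan-1-ol | ICC[C@@H](C)CCO | intermediate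
8 | tert-butyl{[(3S)-5-iodo-3-methylpentyl]oxy}dimethylsilane | ICC[C@@H](C)CCO[Si](C)(C)C(C)(C)C | intermediate
9 | [(3R)-5-(tert-butyldimethylsilyloxy)-3-methylpentyl]lithium, not isolated | [Li]CC[C@@H](C)CCO[Si](C)(C)C(C)(C)C | intermediate
10 | 6-allyl-1-[(3R)-5-(tert-butyldimethylsilyloxy)-3-methylpentyl]-2,6-dimethyl-5-(prop-1-en-2-yl)cyclohex-2-en-1-ol, ring centres as in 3, carbinol configuration not defined | CC1=CC[C@H](C(C)=C)[C@@](C)(CC=C)C1(O)CC[C@@H](C)CCO[Si](C)(C)C(C)(C)C | intermediate
11 | 4-allyl-3-[(3R)-5-(tert-butyldimethylsilyloxy)-3-methylpentyl]-2,4-dimethyl-5-(prop-1-en-2-yl)cyclohex-2-en-1-one, allyl trans and methyl cis to the isopropenyl group | CC1=C(CC[C@@H](C)CCO[Si](C)(C)C(C)(C)C)[C@](C)(CC=C)[C@@H](C(C)=C)CC1=O | intermediate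
12 | 3-{2-[(3R)-5-(tert-butyldimethylsilyloxy)-3-methylpentyl]-1,3-dimethyl-4-oxo-6-(prop-1-en-2-yl)cyclohex-2-en-1-yl}propanal, ring centres as in 11 | CC1=C(CC[C@@H](C)CCO[Si](C)(C)C(C)(C)C)[C@](C)(CCC=O)[C@@H](C(C)=C)CC1=O | intermediate
13 | (E)-N′-tosylhydrazone of aldehyde 12 | CC1=C(CC[C@@H](C)CCO[Si](C)(C)C(C)(C)C)[C@](C)(CC/C=N/NS(=O)(=O)c2ccc(C)cc2)[C@@H](C(C)=C)CC1=O | intermediate
14 | ring-closed N-alkyl-N′-tosylhydrazide at C3 (C3 configuration not defined), not isolated | CC1=C(CC[C@@H](C)CCO[Si](C)(C)C(C)(C)C)[C@]2(C)CCC(NNS(=O)(=O)c3ccc(C)cc3)C(C)(C)[C@H]2CC1=O | intermediate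
15 | ring-closed C3 monoalkyl diazene, not isolated | CC1=C(CC[C@@H](C)CCO[Si](C)(C)C(C)(C)C)[C@]2(C)CCC(N=N)C(C)(C)[C@H]2CC1=O | intermediate
16 | (4aR,8aR)-4-[(3R)-5-(tert-butyldimethylsilyloxy)-3-methylpentyl]-3,4a,8,8-tetramethyl-4a,5,6,7,8,8a-hexahydronaphthalen-2(1H)-one, trans-fused | CC1=C(CC[C@@H](C)CCO[Si](C)(C)C(C)(C)C)[C@]2(C)CCCC(C)(C)[C@H]2CC1=O | intermediate
17 | (3R)-3-methyl-5-[(4aR,8aR)-2,5,5,8a-tetramethyl-3-oxo-3,4,4a,5,6,7,8,8a-octahydronaphthalen-1-yl]pentanoic acid | CC1=C(CC[C@@H](C)CC(=O)O)[C@]2(C)CCCC(C)(C)[C@H]2CC1=O | intermediate
18 | (S)-solketal, [(4S)-2,2-dimethyl-1,3-dioxolan-4-yl]methanol | CC1(C)OC[C@H](CO)O1 | starting material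
19 | [(4R)-2,2-dimethyl-1,3-dioxolan-4-yl]methyl ester of acid 17 | CC1=C(CC[C@@H](C)CC(=O)OC[C@H]3COC(C)(C)O3)[C@]2(C)CCCC(C)(C)[C@H]2CC1=O | intermediate
20 | CNP0316600.2, (2R)-2,3-dihydroxypropyl (3R)-3-methyl-5-[(4aR,8aR)-2,5,5,8a-tetramethyl-3-oxo-3,4,4a,5,6,7,8,8a-octahydronaphthalen-1-yl]pentanoate | CC1=C(CC[C@@H](C)CC(=O)OC[C@H](O)CO)[C@]2(C)CCCC(C)(C)[C@H]2CC1=O | target

**Step count**

Total: 14 steps. Longest linear sequence: 12 steps (steps 3 to 14, from 4). The carvone branch (steps 1 and 2) joins at step 7.

**Steps most likely to fail**

Step 11. The tertiary radical may be reduced by a second hydrogen-atom transfer before it reaches C3, the silane may reduce the C=N bond, or the hydrazide may not lose sulfinate and N2 cleanly. The fallback sets out from 12 and returns at 16; it replaces the traceless nitrogen acceptor by the aldehyde carbonyl and removes the oxygen in a separate operation. Aldehyde 12 is treated with Fe(acac)3 and PhSiH3 in EtOH at 60 °C, so that the C4 radical adds 6-exo to the aldehyde carbon and the alkoxy radical is reduced, giving the C3 carbinol F1. The carbinol is acylated with phenyl chlorothionoformate (pyridine, DMAP, CH2Cl2) to the phenyl thionocarbonate F2. Barton–McCombie deoxygenation (Bu3SnH, AIBN, toluene, 90 °C) should then give 16.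

Step 9. Attack of the oxygen nucleophile at the internal carbon (methyl ketone formation) or palladium-mediated migration of the allyl double bond may compete with aldehyde formation. The fallback sets out from 11 and returns at 12; it uses hydroboration and oxidation instead of a Wacker process. Catalysed hydroboration of 11 with pinacolborane and RhCl(PPh3)3 in THF at rt should take the monosubstituted alkene in preference to the isopropenyl group and the ketone, giving the terminal pinacol boronate F3. Oxidation with NaBO3·4H2O in THF/H2O gives the primary alcohol F4, and Dess–Martin periodinane in CH2Cl2 gives 12.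

Step 8. Chromate ester formation at the hindered tertiary carbinol may be slow, so that ionization and dehydration to a diene outrun the [3,3] shift. The fallback sets out from 10 and returns at 11; it separates the 1,3-shift from the oxidation. Catalytic Ph3SiOReO3 in Et2O at 0 °C should isomerize 10 to the less hindered secondary allylic alcohol F5 with the tetrasubstituted C8=C9 bond. MnO2 in CH2Cl2 then oxidizes the allylic alcohol to 11.

**Further compounds**

F1 | step 11 | ring-closed C3 carbinol of the silyl ether series (C3 configuration not defined) | CC1=C(CC[C@@H](C)CCO[Si](C)(C)C(C)(C)C)[C@]2(C)CCC(O)C(C)(C)[C@H]2CC1=O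
F2 | step 11 | O-phenyl thionocarbonate of F1 | CC1=C(CC[C@@H](C)CCO[Si](C)(C)C(C)(C)C)[C@]2(C)CCC(OC(=S)Oc3ccccc3)C(C)(C)[C@H]2CC1=O
F3 | step 9 | terminal pinacol boronate from 11 | CC1=C(CC[C@@H](C)CCO[Si](C)(C)C(C)(C)C)[C@](C)(CCCB2OC(C)(C)C(C)(C)O2)[C@@H](C(C)=C)CC1=O
F4 | step 9 | 3-hydroxypropyl enone (primary alcohol) | CC1=C(CC[C@@H](C)CCO[Si](C)(C)C(C)(C)C)[C@](C)(CCCO)[C@@H](C(C)=C)CC1=O
F5 | step 8 | transposed secondary allylic alcohol at C7 (carbinol configuration not defined) | CC1=C(CC[C@@H](C)CCO[Si](C)(C)C(C)(C)C)[C@](C)(CC=C)[C@@H](C(C)=C)CC1O
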